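(The runs stem from a simulated flask from invented constants.)

If open intermediate climbs to its plateau early, the question for this flask is how long the plateau stays.

all flasks: free catalyst 33 mM; second catalyst 0.60 mM

| flask | starting material | coupling partner | remark | time |
|---|---|---|---|---|
| winter | 0.15 M | 0.60 M | run made earlier |  |
| dusk | 0.22 M | 0.60 M | run made earlier |  |
| noon | 0.30 M | 1.2 M | run made earlier |  |
| flask | 0.30 M | 0.600 M |  | 6.0 h |

| run | time / h | open intermediate / % | target / % | starting material / % |
|---|---|---|---|---|
| winter | 0.0417 | 32.2 | 1.0 | 67.0 |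
| winter | 0.100 | 36.8 | 1.0 | 64.3 |
| winter | 0.250 | 34.7 | 2.5 | 61.7 |
| winter | 0.667 | 35.0 | 2.5 | 61.2 |
| winter | 1.33 | 33.6 | 6.4 | 58.7 |
| winter | 4.00 | 29.7 | 14.3 | 49.4 |
| dusk | 0.0417 | 32.5 | 0 | 70.3 |
| dusk | 0.100 | 36.3 | 0 | 64.5 |
| dusk | 0.250 | 37.0 | 0 | 62.1 |
| dusk | 0.667 | 36.9 | 3.3 | 63.0 |
| dusk | 1.33 | 31.9 | 2.5 | 60.6 |
| dusk | 4.00 | 32.3 | 9.6 | 55.0 |
| noon | 0.0417 | 32.4 | 1.2 | 67.6 |
| noon | 0.133 | 36.2 | 0 | 61.7 |
| noon | 0.417 | 36.5 | 0.7 | 63.3 |
| noon | 1.33 | 33.3 | 5.0 | 58.0 |
| noon | 4.00 | 28.6 | 10.3 | 49.7 |

(scatter of a reading: 1 percentage point)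

1. time up to 6.0 h at which open intermediate stands highest
2. the amount of open intermediate, in percent of the starting material charged, at that time
3. earliest time at which at least nineteen twentieths of that best amount are there
4. latest time at which they still are

Call open intermediate plus starting material the pool. Open intermediate is 0.373 of the pool in the dusk run at 0.250 h, and 0.375 of it in the winter run at 4.00 h. The share looks constant, so a twentieth lost from the pool is a twentieth lost from open intermediate. The dispute is over how the pool drains. At 4.00 h the winter run has lost 20.9 % of its charge and the dusk run 12.7 %.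

The first chemist holds that a fixed fraction goes each hour, first order in the pool. A twentieth over the mean hourly loss gives a plateau of 1.19 h, whatever the charge.

The second chemist holds that a fixed rate goes, zero order in starting material. She turns the losses into rates. Winter gives 7.84 mM h⁻¹ and dusk 6.99 mM h⁻¹, although winter lost more of its charge. The noon run, with twice the coupling partner, gives 16.3 mM h⁻¹. So the rate follows the partner, and this flask has the partner charge of winter and dusk. Their mean is r = 7.41 mM h⁻¹.

Her quantity is the hold time τ, a twentieth of the charge divided by r 2.02 h. For this flask τ is 2.02 h. I side with her, since the rates agree better than the percentages, and I expect the plateau to last longer than the first view says.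

The forecast, on the second view, gives 0.16 h, 36.6 %, 0.06 h and 2 h, and calls the drain “roughly zero order in substrate and about first order in partner”.

The flask peaks at 0.154 h with 36.4 %, and it reaches the level at 0.0607 h.

    coupling partner + target → over-reaction product (k = 1.00 × 10⁻⁴ M⁻¹ s⁻¹)
    second catalyst + open intermediate ⇌ catalyst intermediate (K = 1300 M⁻¹, k = 48.0 M⁻¹ s⁻¹)
    starting material + free catalyst ⇌ free catalyst + open intermediate (K = 0.580, k = 0.150 M⁻¹ s⁻¹)
    coupling partner + catalyst intermediate ⇌ second catalyst + target (K = 0.120, k = 0.00630 M⁻¹ s⁻¹)

The flask holds the asked level until 2.05 h, against a τ of 2.02 h. At 60.0 h catalyst intermediate in the flask still holds 95.8 % of the second catalyst, more than the 4.19 % standing free. With 0.75 M of starting material and the rest unchanged, τ becomes 5.06 h, shorter than the 6.0 h allowed. That neighbour should therefore end below the asked share of its best, and it ends at 34.4 % against 36.6 %.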